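The ten-membered carbocycle is made by a two-carbon ring expansion, not by a cyclization. Its 2,4-dien-1-one (C1 ketone; C2=C3 trans within the carbocycle because the furanone ring O–C10–C1–C2–C3 holds it, formally 2Z; C4=C5 Z with the C4 methyl) is the trace of an opened cyclobutene C2–C3–C4–C5. The precursor is a lactone-fused cis-cyclooct-2-enone (C2=C5) with a 1-propynyl ether on the C10 oxygen. One silver-catalysed operation adds the ynol ether across the enone (C3–C2 and C4–C5 bonds, furanone ring) and cleaves C2–C5 by 4π electrocyclic opening to give the ten-membered ring. The preformed epoxy acid is esterified last.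

Key step: step 22

Remark: atoms carry germacrane numbers; the C1 carbinol made in step 5 is expected as an epimer mixture and is carried as such (SMILES show the 1S epimer), because C1 becomes a ketone in step 21.

Step 1
Reactants: 1 (S)-citramalic acid
Product: 2 (S)-2-(2,2,4-trimethyl-5-oxo-1,3-dioxolan-4-yl)acetic acid
Conditions: Me2C(OMe)2, TsOH (cat.), rt
Reagents that add atoms: 2,2-dimethoxypropane, COC(C)(C)OC
Why: Acid-catalysed acetalization takes up the α-hydroxy acid (C10 hydroxyl and C1 carboxyl) as the five-membered dioxolanone in preference to the six-membered alternative, which leaves the C8 carboxyl free; C10 (S) is not touched.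

Step 2
Reactants: 2 (S)-2-(2,2,4-trimethyl-5-oxo-1,3-dioxolan-4-yl)acetic acid
Product: 4 (S)-3-hydroxy-3-methyldihydrofuran-2(3H)-one, via hydroxyethyl dioxolanone 3 (not isolated)
Conditions: BH3·SMe2, THF, 0 °C to rt; MeOH; then TsOH (cat.), CH2Cl2, rt
Reagents that add atoms: none
Why: Borane reduces the free carboxylic acid chemoselectively (the dioxolanone carbonyl is ester-like), and alcohol 3 then translactonizes onto C1 under acid with loss of acetone, the sequence known for malic acid; C10 keeps its configuration.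

Step 3
Reactants: 4 (S)-3-hydroxy-3-methyldihydrofuran-2(3H)-one
Product: 5 (S)-3-[(E)-1,2-dichlorovinyloxy]-3-methyldihydrofuran-2(3H)-one
Conditions: KH, Cl2C=CHCl, THF, −50 °C to rt
Reagents that add atoms: trichloroethylene, ClC=C(Cl)Cl
Why: Standard 1,2-dichlorovinyl ether synthesis: the deprotonated tertiary hydroxyl adds to dichloroacetylene generated in the flask and anti protonation gives the E enol ether; the lactone has no α-hydrogen and five-membered lactones resist ring-opening oligomerization.

Step 4
Reactants: 5 (S)-3-[(E)-1,2-dichlorovinyloxy]-3-methyldihydrofuran-2(3H)-one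
Product: 6 (3S)-3-[(E)-1,2-dichlorovinyloxy]-3-methyltetrahydrofuran-2-ol (anomer mixture)
Conditions: i-Bu2AlH, CH2Cl2, −78 °C
Reagents that add atoms: none
Why: Partial reduction of a γ-lactone with i-Bu2AlH at low temperature stops at the lactol, and the chlorinated enol ether is inert to the hydride at −78 °C.

Step 5
Reactants: 6 (3S)-3-[(E)-1,2-dichlorovinyloxy]-3-methyltetrahydrofuran-2-ol
Product: 7 (3S)-3-[(E)-1,2-dichlorovinyloxy]-3-methylhex-5-ene-1,4-diol (C1 vinyl carbinol, epimer mixture)
Conditions: CH2=CHMgBr (3 equiv), THF, −78 to 0 °C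
Reagents that add atoms: vinylmagnesium bromide, C=C[Mg]Br
Why: Grignard addition to the hydroxy aldehyde form of the lactol (one equivalent is spent on the lactol hydroxyl); the C1 carbinol forms with little control, which does not matter because C1 becomes a ketone in step 21.

Step 6
Reactants: 7 (3S)-3-[(E)-1,2-dichlorovinyloxy]-3-methylhex-5-ene-1,4-diol
Product: 8 bis(triethylsilyl) ether of 7
Conditions: Et3SiCl, imidazole, DMF, 0 °C to rt
Reagents that add atoms: chlorotriethylsilane, CC[Si](Cl)(CC)CC
Why: Chlorosilane–imidazole silylation of the primary and the secondary hydroxyl leaves no free hydroxyl for the boron and aluminium reagents that follow.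

Step 7
Reactants: 8 bis(triethylsilyl) ether of 7
Product: 9 C8 aldehyde (3S)-3-[(E)-1,2-dichlorovinyloxy]-3-methyl-4-(triethylsilyloxy)hex-5-enal
Conditions: (COCl)2, DMSO, CH2Cl2, −78 to −30 °C; Et3N
Reagents that add atoms: none
Why: Swern conditions cleave and oxidize a primary triethylsilyl ether directly to the aldehyde while the hindered secondary silyl ether survives (known selective oxidative desilylation).

Step 8
Reactants: 10 monomethyl itaconate (4-methyl ester)
Product: 11 methyl 3-(hydroxymethyl)but-3-enoate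
Conditions: BH3·SMe2, THF, −10 to 0 °C; MeOH
Reagents that add atoms: none
Why: Borane reduces the free carboxylic acid far faster than the methyl ester and faster than it hydroborates the electron-poor acrylic alkene (chemoselective acid reduction).

Step 9
Reactants: 11 methyl 3-(hydroxymethyl)but-3-enoate
Product: 12 methyl 3-[(tert-butyldimethylsilyloxy)methyl]but-3-enoate
Conditions: t-BuMe2SiCl, imidazole, CH2Cl2, rt
Reagents that add atoms: tert-butyldimethylsilyl chloride, CC(C)(C)[Si](C)(C)Cl
Why: Standard silylation of the primary allylic alcohol, done at once to forestall lactonization of the hydroxy ester.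

Step 10
Reactants: 12 methyl 3-[(tert-butyldimethylsilyloxy)methyl]but-3-enoate
Product: 13 3-[(tert-butyldimethylsilyloxy)methyl]but-3-enoic acid
Conditions: LiOH, THF–H2O, 0 °C to rt; then 1 M HCl to pH 4, 0 °C
Reagents that add atoms: lithium hydroxide, [Li+].[OH-]
Why: Saponification of the methyl ester; the carboxylate resists α-deprotonation, so the 1,1-disubstituted alkene stays out of conjugation, and brief cold acidification spares the silyl ether.

Step 11
Reactants: 13 3-[(tert-butyldimethylsilyloxy)methyl]but-3-enoic acid; 14 (R)-4-benzyl-2-oxazolidinone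
Product: 17 (R)-4-benzyl-3-{3-[(tert-butyldimethylsilyloxy)methyl]but-3-enoyl}oxazolidin-2-one, via mixed pivalic anhydride 15 (not isolated), via N-lithio oxazolidinone 16 (not isolated)
Conditions: t-BuCOCl, Et3N, THF, −78 to 0 °C; then 14/n-BuLi, THF, −78 °C
Reagents that add atoms: none
Why: N-acylation of the lithiated auxiliary by the mixed anhydride, which is attacked at its less hindered carbonyl; the auxiliary stereocentre is unchanged.

Step 12
Reactants: 17 (R)-4-benzyl-3-{3-[(tert-butyldimethylsilyloxy)methyl]but-3-enoyl}oxazolidin-2-one; 9 C8 aldehyde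
Product: 19 Evans syn aldol adduct (C7–C8 bond; 7R,8S), via boron dienolate 18 (not isolated)
Conditions: Bu2BOTf, i-Pr2NEt, CH2Cl2, 0 °C; 9, −78 to 0 °C; pH 7 buffer, MeOH, H2O2
Reagents that add atoms: none
Why: Evans syn aldol: the Z(O) boron dienolate 18 reacts at its α-carbon through a chair Zimmerman–Traxler transition state on the face opposite the benzyl group, so the (R)-auxiliary sets C7 and C8 (7,8-syn, as in the target).

Step 13
Reactants: 19 Evans syn aldol adduct
Product: 20 Weinreb amide (N-methoxy-N-methyl amide at C6)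
Conditions: AlMe3, MeONHMe·HCl, CH2Cl2, −20 to 0 °C
Reagents that add atoms: N,O-dimethylhydroxylamine hydrochloride, CNOC.Cl
Why: Weinreb transamination: the aluminium amide made in the flask is delivered by the free C8 hydroxyl to the exocyclic imide carbonyl and releases the auxiliary without epimerization at C7.

Step 14
Reactants: 20 Weinreb amide
Product: 21 β-hydroxy vinyl ketone (C6 ketone, C5 vinyl)
Conditions: CH2=CHMgBr (4 equiv), THF, −78 to −20 °C; cold aqueous NH4Cl–HCl quench
Reagents that add atoms: vinylmagnesium bromide, C=C[Mg]Br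
Why: Weinreb ketone synthesis: the amide takes up one vinyl group only, and the cold acidic quench removes the liberated amine before it can add to the enone or epimerize C7.

Step 15
Reactants: 21 β-hydroxy vinyl ketone
Product: 23 1,3-anti diol monoester (C6 hydroxyl free, C8 isobutyrate), via isobutyraldehyde hemiacetal 22 (not isolated)
Conditions: i-PrCHO (8 equiv), SmI2 (0.3 equiv), THF, −10 °C
Reagents that add atoms: isobutyraldehyde, CC(C)C=O
Why: Evans–Tishchenko reduction: hemiacetal 22 at the C8 oxygen delivers hydride to the samarium-chelated C6 ketone through a chair transition state, which sets C6 anti to C8 (6S), leaves the C6 hydroxyl free and acylates the C8 oxygen.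

Step 16
Reactants: 23 1,3-anti diol monoester
Product: 24 cis-cyclooctene (Z C2=C5; C6 hydroxyl free)
Conditions: second-generation Grubbs catalyst RuCl2(CHPh)(PCy3)(H2IMes) (10 mol%), CH2Cl2 (2 mM), 40 °C
Reagents that add atoms: none
Why: Ring-closing metathesis: the carbene should form at the unhindered C5 vinyl group next to the free C6 hydroxyl, from where only closure onto the C2 vinyl group is possible (closure onto C11=C13 would give a cyclobutene); the eight-membered ring enforces the Z alkene, the chlorinated enol ether is too hindered and electron-poor to react, and high dilution suppresses oligomers.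

Step 17
Reactants: 24 cis-cyclooctene
Product: 25 6-O-triisopropylsilyl ether of 24
Conditions: i-Pr3SiOTf, 2,6-lutidine, CH2Cl2, −78 to 0 °C
Reagents that add atoms: triisopropylsilyl triflate, CC(C)[Si](OS(=O)(=O)C(F)(F)F)(C(C)C)C(C)C
Why: Silyl triflate with 2,6-lutidine silylates the hindered secondary allylic hydroxyl; this group has to survive fluoride in step 20 and to shield C6 from MnO2 in step 21.

Step 18
Reactants: 25 6-O-triisopropylsilyl ether of 24
Product: 26 C8 alcohol
Conditions: i-Bu2AlH (2.5 equiv), CH2Cl2, −78 °C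
Reagents that add atoms: none
Why: Reductive cleavage of the isobutyrate, the only carbonyl group, frees the C8 hydroxyl without touching the silyl ethers or the chlorinated enol ether.

Step 19
Reactants: 26 C8 alcohol
Product: 28 1-propynyl ether on the C10 oxygen (C8 hydroxyl free), via dilithio alkynyl ether 27 (not isolated)
Conditions: n-BuLi (3.3 equiv), THF, −78 to −40 °C; MeI (1.3 equiv), DMPU, −78 to −20 °C
Reagents that add atoms: iodomethane, CI
Why: Standard alkynyl ether synthesis from a 1,2-dichlorovinyl ether: one equivalent of n-BuLi forms the C8 alkoxide and two more (loss of HCl, then chlorine–lithium exchange) give the lithium acetylide in 27, which is methylated on carbon because a lithium alkoxide is far less nucleophilic than an acetylide (as in C-alkylation of alkynol dianions); no carbonyl group is present at this stage.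

Step 20
Reactants: 28 1-propynyl ether on the C10 oxygen
Product: 29 1,8,12-triol (C6 triisopropylsilyl ether kept)
Conditions: Bu4NF (3.5 equiv), THF, 0 °C to rt
Reagents that add atoms: none
Why: Fluoride cleaves the triethylsilyl and the primary tert-butyldimethylsilyl ether much faster than the hindered secondary triisopropylsilyl ether, and the basic conditions preserve the acid-sensitive ynol ether.

Step 21
Reactants: 29 1,8,12-triol
Product: 32 key precursor: trans-lactone-fused cis-cyclooct-2-enone with the 1-propynyl ether on the C10 oxygen, via keto enal 30 (not isolated), via keto lactol 31 (not isolated)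
Conditions: MnO2 (activated, excess), CH2Cl2, rt
Reagents that add atoms: none
Why: MnO2 oxidizes only allylic alcohols: the C1 carbinol (both epimers) gives the cis-enone and the primary allylic alcohol gives enal 30, which the C8 hydroxyl traps as lactol 31 and which is oxidized on to the α-methylene lactone (known oxidative lactonization of 2-methylene-1,4-diols); the lactone is trans-fused as fixed by C7 and C8.

Step 22
Reactants: 32 key precursor
Product: 34 furanone-bridged ten-membered carbocycle (C6 triisopropylsilyl ether), via cyclobutene 33 (not isolated)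
Conditions: AgNTf2 (10 mol%), 4 Å MS, CH2Cl2, −40 °C to rt; then 40 °C if 33 persists
Reagents that add atoms: none
Why: Proposed new method: monovalent silver (AgNTf2) activates the enone, the methyl-bearing ynol ether carbon C4 adds to the enone β-carbon C5, and the enolate carbon C2 closes onto the ketene-oxonium carbon C3 to give cyclobutene 33, whose C2–C5 bond then breaks by conrotatory 4π electrocyclic opening (or its silver-assisted stepwise equivalent), driven by ring strain and by formation of the vinylogous ester. The closest known reactions are the Ficini [2+2] cycloaddition of ynamines and ynamides with cyclic enones, the AgNTf2-catalysed [2+2] cycloaddition of siloxy alkynes with enones, the thermal opening of cis-bicyclo[6.2.0]dec-9-ene to cis,trans-cyclodeca-1,3-diene and the PtCl2-catalysed enyne rearrangement that enlarges a cyclooctene by two carbons. The furanone ring (O, C10, C1, C2, C3) closes in the fused mode imposed by the three-atom tether O–C10–C1 (in the stepwise picture a five-membered enolendo closure onto the digonal C3), the four-membered ring is the [2+2] ring, and the ten-membered carbocycle is not closed by a cyclization but appears when the shared C2–C5 bond opens. No permanent stereocentre is created: the transient centres C2 and C5 are fixed by C10 through the tether (C5 and C9 cis on the new five-membered ring) and by suprafacial addition to the cis alkene, and both are erased on opening, whereas the Z geometry of C4=C5 follows because the furanone forces C1 outward, so that conrotation turns C6 inward. The step needs the regiochemistry C3–C2/C4–C5, which the polarity match (nucleophilic C4, electrophilic C5) and the short tether secure, and it has to outrun retro-ene loss of ketene from the tertiary ynol ether, for which the low temperature is chosen; carbonyl–alkyne metathesis at C1 and the [4+2] pyran mode would require bridgehead-strained bicycles and are excluded by the tether.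

Step 23
Reactants: 34 furanone-bridged ten-membered carbocycle
Product: 35 C6 alcohol
Conditions: HF·pyridine, pyridine, THF, 0 °C to rt
Reagents that add atoms: none
Why: Buffered HF·pyridine cleaves the triisopropylsilyl ether without the basic fluoride that the α-methylene lactone and the dienone would not tolerate; no stereocentre is affected.

Step 24
Reactants: 36 angelic acid
Product: 37 (Z)-2-methylbut-2-en-1-ol
Conditions: LiAlH4, Et2O, 0 °C
Reagents that add atoms: none
Why: Hydride reduction of the acid to the allylic alcohol; LiAlH4 in ether neither reduces nor isomerizes the trisubstituted Z alkene.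

Step 25
Reactants: 37 (Z)-2-methylbut-2-en-1-ol
Product: 38 [(2R,3S)-2,3-dimethyloxiran-2-yl]methanol
Conditions: Ti(Oi-Pr)4 (10 mol%), D-(−)-diethyl tartrate (14 mol%), t-BuOOH, 4 Å MS, CH2Cl2, −20 °C
Reagents that add atoms: tert-butyl hydroperoxide, CC(C)(C)OO
Why: Katsuki–Sharpless asymmetric epoxidation: the D-(−)-tartrate directs oxygen to the face that gives the 2R,3S epoxy alcohol, and the cis relationship between the C3 methyl and the hydroxymethyl group is inherited from the Z alkene.

Step 26
Reactants: 38 [(2R,3S)-2,3-dimethyloxiran-2-yl]methanol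
Product: 40 (2S,3S)-2,3-dimethyloxirane-2-carboxylic acid, via epoxy aldehyde 39 (not isolated)
Conditions: RuCl3 (2 mol%), NaIO4, MeCN–EtOAc–H2O, 0 °C to rt
Reagents that add atoms: water, O
Why: RuO4 generated in situ oxidizes the primary alcohol through aldehyde 39 to the acid without opening the epoxide; the descriptor at C2 changes from R to S only because the priorities change.

Step 27
Reactants: 40 (2S,3S)-2,3-dimethyloxirane-2-carboxylic acid; 35 C6 alcohol
Product: 42 target CNP0258430.1, via mixed Yamaguchi anhydride 41 (not isolated)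
Conditions: 2,4,6-Cl3C6H2COCl, Et3N, THF, rt; then 35, DMAP, toluene, rt
Reagents that add atoms: none
Why: Yamaguchi esterification through mixed anhydride 41 with DMAP as acyl-transfer catalyst acylates hindered secondary alcohols with retention at C6, and the epoxide stereocentres come unchanged from 40.

Compound list
1 | (S)-citramalic acid ((S)-2-hydroxy-2-methylbutanedioic acid) | OC(=O)C[C@](C)(O)C(=O)O | starting material
2 | (S)-2-(2,2,4-trimethyl-5-oxo-1,3-dioxolan-4-yl)acetic acid | C[C@@]1(CC(=O)O)OC(C)(C)OC1=O | intermediate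
3 | (S)-5-(2-hydroxyethyl)-2,2,5-trimethyl-1,3-dioxolan-4-one | C[C@@]1(CCO)OC(C)(C)OC1=O | intermediate (not isolated)
4 | (S)-3-hydroxy-3-methyldihydrofuran-2(3H)-one | C[C@]1(O)CCOC1=O | intermediate
5 | (S)-3-[(E)-1,2-dichlorovinyloxy]-3-methyldihydrofuran-2(3H)-one | C[C@]1(O/C(Cl)=C\Cl)CCOC1=O | intermediate
6 | (3S)-3-[(E)-1,2-dichlorovinyloxy]-3-methyltetrahydrofuran-2-ol, anomer mixture | C[C@]1(O/C(Cl)=C\Cl)CCOC1O | intermediate
7 | (3S)-3-[(E)-1,2-dichlorovinyloxy]-3-methylhex-5-ene-1,4-diol, C1 (hexene C4) epimers, 4S drawn | OCC[C@](C)(O/C(Cl)=C\Cl)[C@@H](O)C=C | intermediate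
8 | 1,4-bis(triethylsilyl) ether of 7 | CC[Si](CC)(CC)OCC[C@](C)(O/C(Cl)=C\Cl)[C@@H](O[Si](CC)(CC)CC)C=C | intermediate
9 | C8 aldehyde: (3S)-3-[(E)-1,2-dichlorovinyloxy]-3-methyl-4-(triethylsilyloxy)hex-5-enal (10S, C1 epimers) | O=CC[C@](C)(O/C(Cl)=C\Cl)[C@@H](O[Si](CC)(CC)CC)C=C | intermediate
10 | monomethyl itaconate (2-methylenebutanedioic acid 4-methyl ester) | C=C(CC(=O)OC)C(=O)O | starting material
11 | methyl 3-(hydroxymethyl)but-3-enoate | C=C(CO)CC(=O)OC | intermediate
12 | methyl 3-[(tert-butyldimethylsilyloxy)methyl]but-3-enoate | C=C(CO[Si](C)(C)C(C)(C)C)CC(=O)OC | intermediate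
13 | 3-[(tert-butyldimethylsilyloxy)methyl]but-3-enoic acid | C=C(CO[Si](C)(C)C(C)(C)C)CC(=O)O | intermediate
14 | (R)-4-benzyl-2-oxazolidinone | O=C1OC[C@@H](Cc2ccccc2)N1 | starting material
15 | mixed anhydride of 13 with pivalic acid | C=C(CO[Si](C)(C)C(C)(C)C)CC(=O)OC(=O)C(C)(C)C | intermediate (not isolated)
16 | N-lithio derivative of 14 | [Li]N1C(=O)OC[C@H]1Cc1ccccc1 | intermediate (not isolated)
17 | (R)-4-benzyl-3-{3-[(tert-butyldimethylsilyloxy)methyl]but-3-enoyl}oxazolidin-2-one | C=C(CO[Si](C)(C)C(C)(C)C)CC(=O)N1C(=O)OC[C@H]1Cc1ccccc1 | intermediate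
18 | Z(O) dibutylboron dienolate of 17 | C=C(CO[Si](C)(C)C(C)(C)C)/C=C(\OB(CCCC)CCCC)N1C(=O)OC[C@H]1Cc1ccccc1 | intermediate (not isolated)
19 | Evans syn aldol adduct: N-acyl oxazolidinone with the C7–C8 bond, C8 hydroxyl, 7,8-syn (7R,8S), 10S, C1 epimers | C=C(CO[Si](C)(C)C(C)(C)C)[C@H]([C@@H](O)C[C@](C)(O/C(Cl)=C\Cl)[C@@H](O[Si](CC)(CC)CC)C=C)C(=O)N1C(=O)OC[C@H]1Cc1ccccc1 | intermediate
20 | Weinreb amide of 19 (N-methoxy-N-methyl amide at C6, stereocentres as in 19) | C=C(CO[Si](C)(C)C(C)(C)C)[C@H]([C@@H](O)C[C@](C)(O/C(Cl)=C\Cl)[C@@H](O[Si](CC)(CC)CC)C=C)C(=O)N(C)OC | intermediate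
21 | β-hydroxy vinyl ketone (C6 ketone, C5 vinyl, C8 hydroxyl, stereocentres as in 19) | C=C(CO[Si](C)(C)C(C)(C)C)[C@H]([C@@H](O)C[C@](C)(O/C(Cl)=C\Cl)[C@@H](O[Si](CC)(CC)CC)C=C)C(=O)C=C | intermediate
22 | hemiacetal of isobutyraldehyde at the C8 oxygen of 21 | C=C(CO[Si](C)(C)C(C)(C)C)[C@H]([C@@H](OC(O)C(C)C)C[C@](C)(O/C(Cl)=C\Cl)[C@@H](O[Si](CC)(CC)CC)C=C)C(=O)C=C | intermediate (not isolated)
23 | 1,3-anti diol monoester: C6 hydroxyl free (6S, anti to C8), C8 isobutyrate, C5 and C2 vinyl groups | C=C(CO[Si](C)(C)C(C)(C)C)[C@H]([C@@H](OC(=O)C(C)C)C[C@](C)(O/C(Cl)=C\Cl)[C@@H](O[Si](CC)(CC)CC)C=C)[C@@H](O)C=C | intermediate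
24 | cis-cyclooctene (Z C2=C5) with C6 hydroxyl, C8 isobutyrate, C1 triethylsilyl ether, dichlorovinyl ether on the C10 oxygen | C=C(CO[Si](C)(C)C(C)(C)C)[C@@H]1[C@@H](OC(=O)C(C)C)C[C@](C)(O/C(Cl)=C\Cl)[C@@H](O[Si](CC)(CC)CC)/C=C\[C@@H]1O | intermediate
25 | 6-O-triisopropylsilyl ether of 24 | C=C(CO[Si](C)(C)C(C)(C)C)[C@@H]1[C@@H](OC(=O)C(C)C)C[C@](C)(O/C(Cl)=C\Cl)[C@@H](O[Si](CC)(CC)CC)/C=C\[C@@H]1O[Si](C(C)C)(C(C)C)C(C)C | intermediate
26 | C8 alcohol from 25 (isobutyrate removed) | C=C(CO[Si](C)(C)C(C)(C)C)[C@@H]1[C@@H](O)C[C@](C)(O/C(Cl)=C\Cl)[C@@H](O[Si](CC)(CC)CC)/C=C\[C@@H]1O[Si](C(C)C)(C(C)C)C(C)C | intermediate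
27 | dilithio species: C8 lithium alkoxide and lithium acetylide of the C10 alkynyl ether | C=C(CO[Si](C)(C)C(C)(C)C)[C@@H]1[C@@H](O[Li])C[C@](C)(OC#C[Li])[C@@H](O[Si](CC)(CC)CC)/C=C\[C@@H]1O[Si](C(C)C)(C(C)C)C(C)C | intermediate (not isolated)
28 | cyclooctene with the 1-propynyl ether on the C10 oxygen, C8 hydroxyl free, silyl ethers at C1, C6 and C12 | C=C(CO[Si](C)(C)C(C)(C)C)[C@@H]1[C@@H](O)C[C@](C)(OC#CC)[C@@H](O[Si](CC)(CC)CC)/C=C\[C@@H]1O[Si](C(C)C)(C(C)C)C(C)C | intermediate
29 | 1,8,12-triol with the 1-propynyl ether and the C6 triisopropylsilyl ether | C=C(CO)[C@@H]1[C@@H](O)C[C@](C)(OC#CC)[C@@H](O)/C=C\[C@@H]1O[Si](C(C)C)(C(C)C)C(C)C | intermediate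
30 | keto enal: C1 enone, C12 aldehyde, C8 hydroxyl | C=C(C=O)[C@@H]1[C@@H](O)C[C@](C)(OC#CC)C(=O)/C=C\[C@@H]1O[Si](C(C)C)(C(C)C)C(C)C | intermediate (not isolated)
31 | keto lactol: C12 lactol closed on the C8 oxygen, C1 enone | C=C1C(O)O[C@H]2C[C@](C)(OC#CC)C(=O)/C=C\[C@H](O[Si](C(C)C)(C(C)C)C(C)C)[C@H]12 | intermediate (not isolated)
32 | key precursor: trans-fused α-methylene-γ-lactone on a cis-cyclooct-2-enone (C1 ketone, Z C2=C5), 1-propynyl ether on the C10 oxygen, C6 triisopropylsilyl ether | C=C1C(=O)O[C@H]2C[C@](C)(OC#CC)C(=O)/C=C\[C@H](O[Si](C(C)C)(C(C)C)C(C)C)[C@H]12 | intermediate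
33 | cyclobutene C2–C3=C4–C5, cis-fused to the eight-membered ring and fused at C2–C3 to the new ring O–C10–C1–C2–C3 (C5 cis to C9 on that ring) | C=C1C(=O)O[C@H]2C[C@]3(C)OC4=C(C)[C@@H]([C@@H]4C3=O)[C@H](O[Si](C(C)C)(C(C)C)C(C)C)[C@H]12 | intermediate (not isolated)
34 | furanone-bridged ten-membered carbocycle: C1 ketone, C2=C3 in the furanone, Z C4=C5, 12,8-lactone, C6 triisopropylsilyl ether | C=C1C(=O)O[C@H]2C[C@]3(C)OC(=CC3=O)/C(C)=C\[C@H](O[Si](C(C)C)(C(C)C)C(C)C)[C@H]12 | intermediate
35 | C6 alcohol of 34 (6S,7S,8S,10S) | C=C1C(=O)O[C@H]2C[C@]3(C)OC(=CC3=O)/C(C)=C\[C@H](O)[C@H]12 | intermediate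
36 | angelic acid ((Z)-2-methylbut-2-enoic acid) | C/C=C(/C)C(=O)O | starting material
37 | (Z)-2-methylbut-2-en-1-ol | C/C=C(/C)CO | intermediate
38 | [(2R,3S)-2,3-dimethyloxiran-2-yl]methanol | OC[C@@]1(C)O[C@H]1C | intermediate
39 | 2,3-dimethyloxirane-2-carbaldehyde (same spatial arrangement as 38) | O=C[C@@]1(C)O[C@H]1C | intermediate (not isolated)
40 | (2S,3S)-2,3-dimethyloxirane-2-carboxylic acid | OC(=O)[C@@]1(C)O[C@H]1C | intermediate
41 | mixed anhydride of 40 with 2,4,6-trichlorobenzoic acid | O=C(OC(=O)c1c(Cl)cc(Cl)cc1Cl)[C@@]1(C)O[C@H]1C | intermediate (not isolated)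
42 | CNP0258430.1: (6S,7R,8S,10S) furanone-bridged germacranolide 35 esterified at the C6 oxygen with (2S,3S)-2,3-dimethyloxirane-2-carboxylic acid | C=C1C(=O)O[C@H]2C[C@]3(C)OC(=CC3=O)/C(C)=C\[C@H](OC(=O)[C@@]3(C)O[C@H]3C)[C@H]12 | target

Total step count: 27. Longest linear sequence: 20 steps (steps 1–7, 12–23 and 27).

Steps most likely to fail

Step 22 (proposed new method). Silver-promoted hydration or retro-ene loss of ketene from the tertiary ynol ether may outpace the cycloaddition. The first C4–C5 bond may also fail to form next to the bulky C6 silyl ether, or the cyclobutene may form and not open. The fallback uses known chemistry: the two-carbon enlargement is done at the carbinol oxidation level by the platinum-catalysed skeletal rearrangement of 1,6-enynes. This reaction is known to widen a tethered cyclooctene by two carbons and is known for heteroatom-substituted alkynes. It sets out from 28. The C8 hydroxyl is capped with Me3SiCl and imidazole to give the 8-O-trimethylsilyl ether F1. PtCl2 (5 mol%) in toluene at 40 °C, or the cationic monovalent gold complex [(t-Bu)2(o-biphenyl)PAu(NCMe)]SbF6 at room temperature, should rearrange the enyne to the ring-expanded 2,3-dihydrofuran diene F2, with C1 still a silyl ether and C2=C3 and Z C4=C5 in place. Bu4NF then gives the triol F3. MnO2 oxidizes its C1 carbinol to the furanone carbonyl and its 2-methylene-1,4-diol to the lactone, which returns to the route at 34.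

Step 16. Intermolecular metathesis (oligomers) may outpace the slow eight-membered closure onto the hindered C2 vinyl group, or the carbene may form at C2 and close the seven-membered ring onto C11=C13. The fallback changes the order of ring formation: the γ-lactone is made first and serves as a rigid template, and the carbocycle is closed onto an enone. It sets out from 23. i-Pr3SiOTf gives the 6-O-silyl ether F4, i-Bu2AlH removes the isobutyrate to give the C8 alcohol F5, and Bu4NF frees the C1 and C12 hydroxyls to give the open-chain triol F6. MnO2 then gives the open-chain α-methylene lactone vinyl ketone F7. In F7 only the C5 vinyl group can carry the ruthenium carbene, because the other alkenes are an enone and an acrylate-type methylene lactone. Ring closure with RuCl2(CHPh)(PCy3)(H2IMes) onto the C1 enone on the trans-fused lactone template should give the cyclooctenone F8. Excess i-Bu2AlH reduces lactone and enone back to the cyclic triol F9. n-BuLi (5.5 equiv) followed by MeI then converts the dichlorovinyl ether into the propynyl ether, which rejoins the route at 29.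

Step 15. Single-electron reduction or polymerization of the sensitive vinyl ketone may compete with the intramolecular hydride transfer, as may retro-aldol cleavage or epimerization at the doubly activated C7. The fallback sets C6 by a reagent-controlled intermolecular reduction instead of the Tishchenko hydride transfer. It sets out from 21. Et3SiOTf and 2,6-lutidine give the 8-O-triethylsilyl ether F10. Corey–Bakshi–Shibata reduction with 2-methyl-CBS-oxazaborolidine (enantiomer chosen for the required C6 configuration) and catecholborane should give the 6S allylic alcohol F11, the branched C7 side presumably acting as the large group. Ring-closing metathesis as in step 16 gives the cyclooctenol F12, and i-Pr3SiOTf gives its 6-O-silyl ether F13. n-BuLi (2.2 equiv) and then MeI give the propynyl ether F14. Bu4NF removes both triethylsilyl groups and the tert-butyldimethylsilyl group and returns to the route at 29.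

Further compounds
F1 | step 22 | 8-O-trimethylsilyl ether of 28 | C=C(CO[Si](C)(C)C(C)(C)C)[C@@H]1[C@@H](O[Si](C)(C)C)C[C@](C)(OC#CC)[C@@H](O[Si](CC)(CC)CC)/C=C\[C@@H]1O[Si](C(C)C)(C(C)C)C(C)C
F2 | step 22 | ring-expanded 2,3-dihydrofuran diene (ten-membered carbocycle, C1 triethylsilyl ether, C2=C3, Z C4=C5, C8 trimethylsilyl ether) | C=C(CO[Si](C)(C)C(C)(C)C)[C@@H]1[C@@H](O[Si](C)(C)C)C[C@]2(C)OC(=C[C@@H]2O[Si](CC)(CC)CC)/C(C)=C\[C@@H]1O[Si](C(C)C)(C(C)C)C(C)C
F3 | step 22 | 1,8,12-triol of F2 (C6 triisopropylsilyl ether kept) | C=C(CO)[C@@H]1[C@@H](O)C[C@]2(C)OC(=C[C@@H]2O)/C(C)=C\[C@@H]1O[Si](C(C)C)(C(C)C)C(C)C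
F4 | step 16 | 6-O-triisopropylsilyl ether of 23 | C=C(CO[Si](C)(C)C(C)(C)C)[C@H]([C@@H](OC(=O)C(C)C)C[C@](C)(O/C(Cl)=C\Cl)[C@@H](O[Si](CC)(CC)CC)C=C)[C@@H](O[Si](C(C)C)(C(C)C)C(C)C)C=C
F5 | step 16 | C8 alcohol from F4 | C=C(CO[Si](C)(C)C(C)(C)C)[C@H]([C@@H](O)C[C@](C)(O/C(Cl)=C\Cl)[C@@H](O[Si](CC)(CC)CC)C=C)[C@@H](O[Si](C(C)C)(C(C)C)C(C)C)C=C
F6 | step 16 | open-chain 1,8,12-triol (C6 triisopropylsilyl ether, dichlorovinyl ether) | C=C(CO)[C@H]([C@@H](O)C[C@](C)(O/C(Cl)=C\Cl)[C@@H](O)C=C)[C@@H](O[Si](C(C)C)(C(C)C)C(C)C)C=C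
F7 | step 16 | open-chain α-methylene-γ-lactone with C1 vinyl ketone and C5 vinyl group | C=C1C(=O)O[C@@H](C[C@](C)(O/C(Cl)=C\Cl)C(=O)C=C)[C@@H]1[C@@H](O[Si](C(C)C)(C(C)C)C(C)C)C=C
F8 | step 16 | lactone-fused cis-cyclooct-2-enone with the dichlorovinyl ether (analogue of 32) | C=C1C(=O)O[C@H]2C[C@](C)(O/C(Cl)=C\Cl)C(=O)/C=C\[C@H](O[Si](C(C)C)(C(C)C)C(C)C)[C@H]12
F9 | step 16 | cyclic 1,8,12-triol with the dichlorovinyl ether (C1 epimers) | C=C(CO)[C@@H]1[C@@H](O)C[C@](C)(O/C(Cl)=C\Cl)C(O)/C=C\[C@@H]1O[Si](C(C)C)(C(C)C)C(C)C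
F10 | step 15 | 8-O-triethylsilyl ether of 21 | C=C(CO[Si](C)(C)C(C)(C)C)[C@H]([C@@H](O[Si](CC)(CC)CC)C[C@](C)(O/C(Cl)=C\Cl)[C@@H](O[Si](CC)(CC)CC)C=C)C(=O)C=C
F11 | step 15 | 6S allylic alcohol from F10 (C8 triethylsilyl ether) | C=C(CO[Si](C)(C)C(C)(C)C)[C@H]([C@@H](O[Si](CC)(CC)CC)C[C@](C)(O/C(Cl)=C\Cl)[C@@H](O[Si](CC)(CC)CC)C=C)[C@@H](O)C=C
F12 | step 15 | cis-cyclooctenol from F11 (C6 hydroxyl free, C8 triethylsilyl ether) | C=C(CO[Si](C)(C)C(C)(C)C)[C@@H]1[C@@H](O[Si](CC)(CC)CC)C[C@](C)(O/C(Cl)=C\Cl)[C@@H](O[Si](CC)(CC)CC)/C=C\[C@@H]1O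
F13 | step 15 | 6-O-triisopropylsilyl ether of F12 | C=C(CO[Si](C)(C)C(C)(C)C)[C@@H]1[C@@H](O[Si](CC)(CC)CC)C[C@](C)(O/C(Cl)=C\Cl)[C@@H](O[Si](CC)(CC)CC)/C=C\[C@@H]1O[Si](C(C)C)(C(C)C)C(C)C
F14 | step 15 | 1-propynyl ether from F13 (C8 triethylsilyl ether) | C=C(CO[Si](C)(C)C(C)(C)C)[C@@H]1[C@@H](O[Si](CC)(CC)CC)C[C@](C)(OC#CC)[C@@H](O[Si](CC)(CC)CC)/C=C\[C@@H]1O[Si](C(C)C)(C(C)C)C(C)C
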